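**Plan**
- Target: 8-(2,4-dihydroxy-6-pentylphenoxy)-6-hydroxy-3-pentylisocoumarin, with the isocoumarin numbered C1(=O), O2, C3 … C8a throughout.
- Retrosynthesis: cut first the diaryl ether bond C8–O (isocoumarin 8-triflate plus 2,4-dimethoxy-6-pentylphenol), then O2–C1 and C4a–C8a together, then C5–C4a and C7–C6 of the open chain.
- Enabling feature: the chain C1–C8a–C8(O)–C7–C6(O)–C5–C4a–C4–C3(O)–C5H11 carries oxygen on every second carbon, so a dioxinone (C1, C8a, C8), two ketones (C6, C4a) and a masked ketone (C3) can fold into the benzene ring and the pyranone.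
- Forward: two Claisen acylations build the chain; in one operation the benzene ring of the isocoumarin closes first (aldol, aromatisation) and the pyranone second (enol lactonisation); ring B, from olivetol dimethyl ether, is attached last by C–O coupling, followed by global demethylation.
- The coupling polarity is chosen so that the isocoumarin is the electrophile (8-triflate), because direct arylation of the chelated 8-OH with an electron-rich, doubly ortho-substituted aryl donor is the weak alternative.
- Stereochemistry: none to set; the target has no stereocentre.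

Key step: step 5

**Step 1**
Reactants: 1 2,2,6-trimethyl-4H-1,3-dioxin-4-one
Product: 2 2,2-dimethyl-6-(2-oxopropyl)-4H-1,3-dioxin-4-one
Conditions: LiN(SiMe3)2 (2 equiv), THF, −78 °C; then AcCl (1 equiv), −78 °C; 1 M HCl quench
Reagents that add atoms: acetyl chloride, CC(=O)Cl
Why: Claisen-type C-acylation of a vinylogous ester dienolate: the base removes a proton from the C6 methyl group, acetyl chloride acylates that γ-carbon, and the second equivalent of dienolate takes up the acidic proton of the β-keto product.

**Step 2**
Reactants: 3 methyl 3-oxooctanoate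
Product: 4 methyl 2-(2-pentyl-1,3-dioxolan-2-yl)acetate
Conditions: HOCH2CH2OH, TsOH·H2O (cat.), toluene, reflux, Dean–Stark
Reagents that add atoms: ethylene glycol, OCCO
Why: Acid-catalysed ketalisation driven by azeotropic removal of water; only the ketone of the β-keto ester reacts, as in the standard protection of acetoacetates.

**Step 3**
Reactants: 4 methyl 2-(2-pentyl-1,3-dioxolan-2-yl)acetate
Product: 5 2-(2-pentyl-1,3-dioxolan-2-yl)acetic acid
Conditions: LiOH, THF/MeOH/H2O, rt; then 1 M HCl to pH 4, 0 °C, rapid extraction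
Reagents that add atoms: lithium hydroxide, [Li+].[OH-]
Why: Ester saponification; the dioxolane is inert to hydroxide and should survive the brief, cold, mildly acidic work-up.

**Step 4**
Reactants: 2 2,2-dimethyl-6-(2-oxopropyl)-4H-1,3-dioxin-4-one; 5 2-(2-pentyl-1,3-dioxolan-2-yl)acetic acid
Product: 7 2,2-dimethyl-6-[2,4-dioxo-5-(2-pentyl-1,3-dioxolan-2-yl)pentyl]-4H-1,3-dioxin-4-one, via acyl imidazolide 6 (not isolated)
Conditions: 5, CDI, THF, rt; separately 2 (2 equiv), LiN(i-Pr)2 (4.2 equiv), THF, −78 °C; add 6, −78 → −40 °C; aq NH4Cl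
Reagents that add atoms: none
Why: Claisen-type C-acylation of a 1,3-dicarbonyl dianion: the second deprotonation of 2 occurs at the terminal methyl group, this more basic carbanion attacks the acyl imidazolide, and the product is held at once as its enolate so that no second addition follows.

**Step 5**
Reactants: 7 2,2-dimethyl-6-[2,4-dioxo-5-(2-pentyl-1,3-dioxolan-2-yl)pentyl]-4H-1,3-dioxin-4-one
Product: 10 6,8-dihydroxy-3-pentyl-1H-isochromen-1-one, via ketal benzodioxinone 8 (not isolated), via keto benzodioxinone 9 (not isolated)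
Conditions: Et3N, CH2Cl2, rt; evaporate; then TsOH·H2O, wet toluene, 80 °C
Reagents that add atoms: water, O
Why: Et3N deprotonates the C7 methylene to the extended dioxinone dienolate, whose C8a carbon adds to the C4a ketone in an intramolecular aldol reaction; loss of water and enolisation of the C6 ketone should then give the benzodioxinone-masked resorcylate 8, as in the known biomimetic aromatisation of diketo-dioxinones to resorcylates. The carbocycle closes in a 6-(enolexo)-exo-trig mode. Aqueous acid then hydrolyses the dioxolane to ketone 9, and the enol oxygen of that C3 ketone adds to the benzodioxinone carbonyl C1 in a 6-exo-trig acyl substitution that expels the phenol-bound hemiketal as acetone; this is the acid-promoted enol lactonisation of 2-(2-oxoalkyl)benzoate derivatives to isocoumarins. No stereocentre is formed. The step needs fold selectivity, and the substrate secures it: C3 stays a ketal until the arene exists, so C4a is the only ketone that a stabilised carbanion can reach through a six-membered transition state, and the trans arrangement of chain and carbonyl across the dioxinone double bond keeps C1 out of reach of the chain enolates.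

**Step 6**
Reactants: 10 6,8-dihydroxy-3-pentyl-1H-isochromen-1-one
Product: 11 8-hydroxy-6-methoxy-3-pentyl-1H-isochromen-1-one
Conditions: MeI (1.05 equiv), K2CO3, acetone, rt
Reagents that add atoms: iodomethane, CI
Why: Williamson etherification, selective for the free and more acidic 6-OH because the 8-OH is tied up in a hydrogen bond to the lactone carbonyl.

**Step 7**
Reactants: 11 8-hydroxy-6-methoxy-3-pentyl-1H-isochromen-1-one
Product: 12 6-methoxy-1-oxo-3-pentyl-1H-isochromen-8-yl trifluoromethanesulfonate
Conditions: Tf2O, pyridine, CH2Cl2, 0 °C → rt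
Reagents that add atoms: trifluoromethanesulfonic anhydride, O=S(=O)(OS(=O)(=O)C(F)(F)F)C(F)(F)F
Why: O-sulfonylation of a phenol; the highly electrophilic anhydride with pyridine overcomes the chelation of peri-hydroxy carbonyl compounds, and turns the least reactive oxygen of the core into the electrophilic site for ether formation.

**Step 8**
Reactants: 13 1,3-dimethoxy-5-pentylbenzene (olivetol dimethyl ether)
Product: 14 2,4-dimethoxy-6-pentylbenzaldehyde
Conditions: POCl3, DMF, 0 → 70 °C; then ice-water
Reagents that add atoms: N,N-dimethylformamide, CN(C)C=O; water, O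
Why: Vilsmeier–Haack formylation; the chloroiminium ion attacks the position para to one methoxy group and ortho to the other in preference to the more crowded position between the two methoxy groups, as with 3,5-dimethoxytoluene.

**Step 9**
Reactants: 14 2,4-dimethoxy-6-pentylbenzaldehyde
Product: 16 2,4-dimethoxy-6-pentylphenol, via aryl formate 15 (not isolated)
Conditions: mCPBA, CH2Cl2, 0 °C → rt; aq NaHCO3 wash; then K2CO3 (cat.), MeOH, rt, under argon
Reagents that add atoms: 3-chloroperoxybenzoic acid, OOC(=O)c1cccc(Cl)c1
Why: Baeyer–Villiger (Dakin-type) oxidation in which the aryl group, made electron-rich by its ortho and para methoxy groups, migrates to oxygen, followed by methanolysis of the formate.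

**Step 10**
Reactants: 12 6-methoxy-1-oxo-3-pentyl-1H-isochromen-8-yl trifluoromethanesulfonate; 16 2,4-dimethoxy-6-pentylphenol
Product: 17 8-(2,4-dimethoxy-6-pentylphenoxy)-6-methoxy-3-pentyl-1H-isochromen-1-one
Conditions: Pd(OAc)2 (5 mol %), tBuXPhos (10 mol %), K3PO4, toluene, 100 °C
Reagents that add atoms: none
Why: Palladium-catalysed C–O cross-coupling (Buchwald–Hartwig diaryl ether synthesis): the electron-poor triflate next to the carbonyl adds readily to zerovalent palladium, the bulky di-tert-butyl biaryl phosphine forces reductive elimination with the electron-rich phenoxide, and poorly soluble K3PO4 keeps free phenoxide low enough to limit attack at sulfur.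

**Step 11**
Reactants: 17 8-(2,4-dimethoxy-6-pentylphenoxy)-6-methoxy-3-pentyl-1H-isochromen-1-one
Product: 18 8-(2,4-dihydroxy-6-pentylphenoxy)-6-hydroxy-3-pentyl-1H-isochromen-1-one (target)
Conditions: BBr3 (8 equiv), CH2Cl2, −78 °C → rt; then MeOH, H2O
Reagents that add atoms: none
Why: Lewis-acid cleavage of aryl methyl ethers, in which bromide attacks the methyl group of each boron-bound oxonium by SN2; the diaryl ether has no such carbon, and the isocoumarin lactone is known to tolerate the reagent.

**Compound list**
1 | 2,2,6-trimethyl-4H-1,3-dioxin-4-one | CC1=CC(=O)OC(C)(C)O1 | starting material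
2 | 2,2-dimethyl-6-(2-oxopropyl)-4H-1,3-dioxin-4-one | CC(=O)CC1=CC(=O)OC(C)(C)O1 | intermediate
3 | methyl 3-oxooctanoate | CCCCCC(=O)CC(=O)OC | starting material
4 | methyl 2-(2-pentyl-1,3-dioxolan-2-yl)acetate | CCCCCC1(CC(=O)OC)OCCO1 | intermediate
5 | 2-(2-pentyl-1,3-dioxolan-2-yl)acetic acid | CCCCCC1(CC(=O)O)OCCO1 | intermediate
6 | 1-(1H-imidazol-1-yl)-2-(2-pentyl-1,3-dioxolan-2-yl)ethan-1-one (acyl imidazolide, not isolated) | CCCCCC1(CC(=O)n2ccnc2)OCCO1 | intermediate
7 | 2,2-dimethyl-6-[2,4-dioxo-5-(2-pentyl-1,3-dioxolan-2-yl)pentyl]-4H-1,3-dioxin-4-one | CCCCCC1(CC(=O)CC(=O)CC2=CC(=O)OC(C)(C)O2)OCCO1 | intermediate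
8 | 7-hydroxy-2,2-dimethyl-5-[(2-pentyl-1,3-dioxolan-2-yl)methyl]-4H-1,3-benzodioxin-4-one (not isolated) | CCCCCC1(Cc2cc(O)cc3OC(C)(C)OC(=O)c23)OCCO1 | intermediate
9 | 7-hydroxy-2,2-dimethyl-5-(2-oxoheptyl)-4H-1,3-benzodioxin-4-one (not isolated) | CCCCCC(=O)Cc1cc(O)cc2OC(C)(C)OC(=O)c12 | intermediate
10 | 6,8-dihydroxy-3-pentyl-1H-isochromen-1-one | CCCCCc1cc2cc(O)cc(O)c2c(=O)o1 | intermediate
11 | 8-hydroxy-6-methoxy-3-pentyl-1H-isochromen-1-one | CCCCCc1cc2cc(OC)cc(O)c2c(=O)o1 | intermediate
12 | 6-methoxy-1-oxo-3-pentyl-1H-isochromen-8-yl trifluoromethanesulfonate | CCCCCc1cc2cc(OC)cc(OS(=O)(=O)C(F)(F)F)c2c(=O)o1 | intermediate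
13 | 1,3-dimethoxy-5-pentylbenzene (olivetol dimethyl ether) | CCCCCc1cc(OC)cc(OC)c1 | starting material
14 | 2,4-dimethoxy-6-pentylbenzaldehyde | CCCCCc1cc(OC)cc(OC)c1C=O | intermediate
15 | 2,4-dimethoxy-6-pentylphenyl formate (not isolated) | CCCCCc1cc(OC)cc(OC)c1OC=O | intermediate
16 | 2,4-dimethoxy-6-pentylphenol | CCCCCc1cc(OC)cc(OC)c1O | intermediate
17 | 8-(2,4-dimethoxy-6-pentylphenoxy)-6-methoxy-3-pentyl-1H-isochromen-1-one | CCCCCc1cc2cc(OC)cc(Oc3c(OC)cc(OC)cc3CCCCC)c2c(=O)o1 | intermediate
18 | 8-(2,4-dihydroxy-6-pentylphenoxy)-6-hydroxy-3-pentyl-1H-isochromen-1-one | CCCCCc1cc2cc(O)cc(Oc3c(O)cc(O)cc3CCCCC)c2c(=O)o1 | target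

**Totals**
Total step count: 11.
Longest linear sequence: 8 steps (3 → 4 → 5 → 7 → 10 → 11 → 12 → 17 → 18; steps 2, 3, 4, 5, 6, 7, 10, 11).

**Steps most likely to fail**

1. Step 10 (C–O coupling). Sulfonyl transfer from the triflate to the phenoxide would return 11. Reductive elimination from the crowded aryl palladium phenoxide may also be slow and let hydrodetriflation take over. The fallback reverses the polarity and arylates the chelated phenol without a metal, setting out from 13 and 11. Iodination of 13 (NIS, cat. TFA, MeCN) should give 2-iodo-1,5-dimethoxy-3-pentylbenzene F1. Oxidation to trivalent iodine (mCPBA, TsOH·H2O, MeCN) should give [hydroxy(tosyloxy)iodo]-2,4-dimethoxy-6-pentylbenzene F2, used in the same flask. Electrophilic substitution of a second equivalent of 13 should give the symmetrical bis(2,4-dimethoxy-6-pentylphenyl)iodonium tosylate F3, which poses no question of which aryl group is transferred. The potassium phenoxide of 11 (t-BuOK, THF/toluene, rt to 60 °C) should then undergo ligand coupling at iodine, a process that tolerates ortho substituents on both partners, and the route is rejoined at 17.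

2. Step 4 (dianion acylation). Proton transfer from the α-methylene of the imidazolide to the dianion, β-elimination that opens the dioxolane, and O-acylation could all erode the C-acylation. The fallback replaces the Claisen step by aldol addition and oxidation, setting out from 4 and 2. Reduction of 4 with i-Bu2AlH (CH2Cl2, −78 °C) should give 2-(2-pentyl-1,3-dioxolan-2-yl)acetaldehyde F4. The dianion of 2 (LiN(i-Pr)2, THF, −78 °C) should add to it quickly to give racemic 6-[4-hydroxy-2-oxo-5-(2-pentyl-1,3-dioxolan-2-yl)pentyl]-2,2-dimethyl-4H-1,3-dioxin-4-one F5. Dess–Martin oxidation (NaHCO3, CH2Cl2) of the β-hydroxy ketone should then give 7.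

3. Step 5 (key cascade). The acid stage may stall at keto benzodioxinone 9 because the enol attacks the acetonide-bound carbonyl too slowly, or the acetonide may hydrolyse to the acid before ring closure. The fallback keeps the same C8a–C4a aldol but switches to the ketene-trapping mode, setting out from 7. Heating in toluene with MeOH (retro-[4+2] to the acylketene, trapped by methanol) should give methyl 3,5,7-trioxo-8-(2-pentyl-1,3-dioxolan-2-yl)octanoate F6. Base-mediated aldol aromatisation (K2CO3, MeOH, then mild acid) should give methyl 2,4-dihydroxy-6-[(2-pentyl-1,3-dioxolan-2-yl)methyl]benzoate F7. TsOH·H2O in wet toluene at 90 °C should remove the ketal to give methyl 2,4-dihydroxy-6-(2-oxoheptyl)benzoate F8, whose enol lactonises onto the methyl ester, and the route is rejoined at 10.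

**Further compounds**
F1 | step 10 | 2-iodo-1,5-dimethoxy-3-pentylbenzene | CCCCCc1cc(OC)cc(OC)c1I
F2 | step 10 | [hydroxy(tosyloxy)iodo]-2,4-dimethoxy-6-pentylbenzene | CCCCCc1cc(OC)cc(OC)c1I(O)OS(=O)(=O)c1ccc(C)cc1
F3 | step 10 | bis(2,4-dimethoxy-6-pentylphenyl)iodonium 4-methylbenzenesulfonate | CCCCCc1cc(OC)cc(OC)c1[I+]c1c(OC)cc(OC)cc1CCCCC.Cc1ccc(cc1)S(=O)(=O)[O-]
F4 | step 4 | 2-(2-pentyl-1,3-dioxolan-2-yl)acetaldehyde | CCCCCC1(CC=O)OCCO1
F5 | step 4 | racemic 6-[4-hydroxy-2-oxo-5-(2-pentyl-1,3-dioxolan-2-yl)pentyl]-2,2-dimethyl-4H-1,3-dioxin-4-one | CCCCCC1(CC(O)CC(=O)CC2=CC(=O)OC(C)(C)O2)OCCO1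
F6 | step 5 | methyl 3,5,7-trioxo-8-(2-pentyl-1,3-dioxolan-2-yl)octanoate | CCCCCC1(CC(=O)CC(=O)CC(=O)CC(=O)OC)OCCO1
F7 | step 5 | methyl 2,4-dihydroxy-6-[(2-pentyl-1,3-dioxolan-2-yl)methyl]benzoate | CCCCCC1(Cc2cc(O)cc(O)c2C(=O)OC)OCCO1
F8 | step 5 | methyl 2,4-dihydroxy-6-(2-oxoheptyl)benzoate | CCCCCC(=O)Cc1cc(O)cc(O)c1C(=O)OC
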